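Ring B (C6–C11) is read as a masked isoprene Diels–Alder adduct: the C8/C9 bromochloride is the retron of a C8=C9 alkene, and C10–C11 with C6–C7 are the two σ-bonds of a [4+2] cycloaddition between isoprene and an exocyclic enone whose methylene carbon becomes C11. A chiral Brønsted acid thereby closes ring B and sets the quaternary spiro carbon C6 in one operation from an achiral, dimedone-derived 6-methylidene vinylogous ester. The remaining centres are relayed from C6: C4 by thermodynamic equatorial bromination, C3 by hydride delivery anti to the axial C5 methyl, C8/C9 by anti bromochlorination of the alkene face left open by the C1 methylidene.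

Key step: step 3

Remark: target locants are used for all spiro compounds (ring A = C1–C5, spiro carbon C6, ring B = C7–C11; C7 is the CH2 next to C8, C11 stems from the exocyclic methylene of 6); the CIP descriptor at C6 changes from R to S when bromine enters at C4, although the centre is not touched.
Remark: the sense of induction of the chiral acid with 6 is assumed; the catalyst antipode that leads to (6R)-8 is to be used.

Step 1
Reactants: 1 dimedone (5,5-dimethylcyclohexane-1,3-dione); 2 2-methylpropan-1-ol (isobutanol)
Product: 3 5,5-dimethyl-3-(2-methylpropoxy)cyclohex-2-en-1-one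
Conditions: TsOH·H2O (cat.), toluene, reflux, azeotropic removal of water
Reagents that add atoms: none
Why: Acid-catalysed enol ether formation from the symmetrical cyclic 1,3-diketone should give the vinylogous ester without any regio- or stereochemical issue.

Step 2
Reactants: 3 5,5-dimethyl-3-(2-methylpropoxy)cyclohex-2-en-1-one
Product: 6 5,5-dimethyl-6-methylidene-3-(2-methylpropoxy)cyclohex-2-en-1-one, via Mannich base 4 (not isolated), via quaternary ammonium iodide 5 (not isolated)
Conditions: LiN(iPr)2 (LDA), THF, −78 °C; CH2=NMe2+ I−, −78 °C → rt; MeI, CH2Cl2, rt; aq. NaHCO3, rt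
Reagents that add atoms: N,N-dimethylmethylideneammonium iodide, C=[N+](C)C.[I-]
Why: Kinetic deprotonation of a 3-alkoxy enone occurs at the α′ carbon (C6), the enolate adds to the iminium salt (Mannich reaction), and N-methylation followed by base-induced β-elimination of trimethylamine unveils the exocyclic enone (α-methylenation via a Mannich base); no stereocentre is formed and the adjacent gem-dimethyl group retards dimerisation.

Step 3
Reactants: 6 5,5-dimethyl-6-methylidene-3-(2-methylpropoxy)cyclohex-2-en-1-one; 7 isoprene (2-methylbuta-1,3-diene)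
Product: 8 (6R)-5,5,9-trimethyl-3-(2-methylpropoxy)spiro[5.5]undeca-2,8-dien-1-one
Conditions: chiral imidodiphosphorimidate (IDPi) Brønsted acid (2 mol %), 7 (5 equiv), CH2Cl2, −40 °C
Reagents that add atoms: none
Why: The chiral acid protonates the vinylogous ester carbonyl of 6, and the ion pair undergoes an asynchronous concerted [4+2] cycloaddition in which the bond from the exocyclic methylene carbon (C11) to C1 of isoprene (C10) runs ahead of the C6–C7 bond. The closest known reaction type is the confined-acid-catalysed asymmetric spirocyclising Diels–Alder reaction of exocyclic enones with simple dienes. Ring B is closed as a six-membered ring by intermolecular cycloaddition, which forms C10–C11 and C6–C7 and leaves the C8=C9 alkene as the handle for the two halogens. The only new stereocentre, quaternary C6, is set by the chiral counter-anion, which shields one face of the s-cis exocyclic enone. The step needs para regioselectivity, secured by the larger HOMO coefficient at C1 of isoprene and the larger LUMO coefficient at the methylene carbon, and chemoselectivity for the exocyclic alkene over the endocyclic C2=C3 alkene, which is trisubstituted and deactivated by the alkoxy donor.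

Step 4
Reactants: 8 (6R)-5,5,9-trimethyl-3-(2-methylpropoxy)spiro[5.5]undeca-2,8-dien-1-one; 9 tributyl[(methoxymethoxy)methyl]stannane
Product: 12 (6R)-1-(hydroxymethyl)-5,5,9-trimethylspiro[5.5]undeca-1,8-dien-3-one, via tertiary carbinol 10 (not isolated), via MOM ether 11 (not isolated)
Conditions: 9, n-BuLi, THF, −78 °C; CeCl3; 8, −78 → 0 °C; then HCl, MeOH–THF–H2O, 45 °C
Reagents that add atoms: water, O
Why: Tin–lithium exchange gives the α-alkoxymethyl nucleophile, whose cerium reagent adds 1,2 to the hindered C1 carbonyl, and acid then ionises the tertiary allylic carbinol, hydrolyses the enol ether (Stork–Danheiser transposition) and cleaves the acetal; the C1 carbinol centre is destroyed on dehydration and C6 is untouched.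

Step 5
Reactants: 12 (6R)-1-(hydroxymethyl)-5,5,9-trimethylspiro[5.5]undeca-1,8-dien-3-one
Product: 15 (4S,6S)-4-bromo-1-(hydroxymethyl)-5,5,9-trimethylspiro[5.5]undeca-1,8-dien-3-one, via bis-silyl dienol ether 13 (not isolated), via epimeric bromo ketone silyl ether 14 (not isolated)
Conditions: LiN(iPr)2 (2.2 equiv), Me3SiCl (2.5 equiv), THF, −78 °C; NBS (1.0 equiv), −78 °C; then TsOH·H2O (cat.), MeOH–CH2Cl2, rt
Reagents that add atoms: N-bromosuccinimide (NBS), O=C1CCC(=O)N1Br
Why: The alkoxide directs the second deprotonation to the α′ carbon C4 (kinetic cross-conjugated dienolate, as with isophorone), the silyl dienol ether is brominated at C4 (silyl enol ether halogenation), and acid-catalysed enolisation with methanolysis of the O-silyl ether should funnel both C4 epimers to the equatorial bromide of the favoured ring A conformer, in which C7 (whose neighbour C8 is sp2 and carries no axial hydrogen) lies equatorial beside the C1 substituent and C11 is axial, i.e. bromine cis to C7 (4S).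

Step 6
Reactants: 15 (4S,6S)-4-bromo-1-(hydroxymethyl)-5,5,9-trimethylspiro[5.5]undeca-1,8-dien-3-one
Product: 16 (3R,4S,6S)-4-bromo-1-(hydroxymethyl)-5,5,9-trimethylspiro[5.5]undeca-1,8-dien-3-ol
Conditions: iBu2AlH (DIBAL, 3 equiv), CH2Cl2, −78 °C; aq. KNaC4H4O6 work-up
Reagents that add atoms: none
Why: DIBAL effects 1,2-reduction of the enone with hydride approaching C3 anti to the pseudo-axial C5 methyl group (the usual equatorial attack on 3,3-dimethylcyclohexanone-type ketones), which should place the new hydroxyl axial and cis to the equatorial bromine (3R).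

Step 7
Reactants: 16 (3R,4S,6S)-4-bromo-1-(hydroxymethyl)-5,5,9-trimethylspiro[5.5]undeca-1,8-dien-3-ol
Product: 19 (3R,4S,6S)-4-bromo-5,5,9-trimethyl-1-methylidenespiro[5.5]undec-8-en-3-ol, via allylic sulfonyl hydrazine 17 (not isolated), via allylic diazene 18 (not isolated)
Conditions: 2-nitrobenzenesulfonyl hydrazide (NBSH), PPh3, DEAD, N-methylmorpholine, −30 °C → rt
Reagents that add atoms: none
Why: Mitsunobu displacement of the unhindered primary allylic alcohol by the sulfonyl hydrazide (the neopentyl-like secondary C3 alcohol should not react), loss of sulfinic acid and retro-ene extrusion of N2 from the allylic diazene (reductive 1,3-transposition of an allylic alcohol) deliver hydrogen to C2 and move the alkene to the exocyclic position without touching a stereocentre.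

Step 8
Reactants: 19 (3R,4S,6S)-4-bromo-5,5,9-trimethyl-1-methylidenespiro[5.5]undec-8-en-3-ol
Product: 20 (3R,4S,6S,8S,9S)-4,8-dibromo-9-chloro-5,5,9-trimethyl-1-methylidenespiro[5.5]undecan-3-ol (target)
Conditions: NBS (1.0 equiv), LiCl (5 equiv), MeCN–THF, −30 → 0 °C
Reagents that add atoms: N-bromosuccinimide (NBS), O=C1CCC(=O)N1Br; lithium chloride, [Li+].[Cl-]
Why: In this electrophilic anti bromochlorination the C1 methylidene lies over the ring B face that carries C1 next to C8 in the favoured conformer, so Br+ should be taken up by the more electron-rich trisubstituted C8=C9 alkene on the face syn to C5 and chloride should open the bromonium ion anti at the tertiary C9 (Markovnikov), giving bromine at C8 cis to C5 and chlorine at C9 trans to it (8S,9S).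

Compound list
1 | dimedone (5,5-dimethylcyclohexane-1,3-dione) | CC1(C)CC(=O)CC(=O)C1 | starting material
2 | 2-methylpropan-1-ol (isobutanol) | CC(C)CO | starting material
3 | 5,5-dimethyl-3-(2-methylpropoxy)cyclohex-2-en-1-one | CC(C)COC1=CC(=O)CC(C)(C)C1 | intermediate
4 | 6-[(dimethylamino)methyl]-5,5-dimethyl-3-(2-methylpropoxy)cyclohex-2-en-1-one (racemic Mannich base) | CC(C)COC1=CC(=O)C(CN(C)C)C(C)(C)C1 | intermediate
5 | N-methyl quaternary ammonium iodide of 4 | CC(C)COC1=CC(=O)C(C[N+](C)(C)C)C(C)(C)C1.[I-] | intermediate
6 | 5,5-dimethyl-6-methylidene-3-(2-methylpropoxy)cyclohex-2-en-1-one | CC(C)COC1=CC(=O)C(=C)C(C)(C)C1 | intermediate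
7 | isoprene (2-methylbuta-1,3-diene) | C=CC(C)=C | starting material
8 | (6R)-5,5,9-trimethyl-3-(2-methylpropoxy)spiro[5.5]undeca-2,8-dien-1-one | O=C1C=C(OCC(C)C)CC(C)(C)[C@]12CCC(C)=CC2 | intermediate
9 | tributyl[(methoxymethoxy)methyl]stannane | CCCC[Sn](CCCC)(CCCC)COCOC | starting material
10 | (6R)-1-[(methoxymethoxy)methyl]-5,5,9-trimethyl-3-(2-methylpropoxy)spiro[5.5]undeca-2,8-dien-1-ol, both C1 epimers | COCOCC1(O)C=C(OCC(C)C)CC(C)(C)[C@]12CCC(C)=CC2 | intermediate
11 | (6R)-1-[(methoxymethoxy)methyl]-5,5,9-trimethylspiro[5.5]undeca-1,8-dien-3-one | COCOCC1=CC(=O)CC(C)(C)[C@]12CCC(C)=CC2 | intermediate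
12 | (6R)-1-(hydroxymethyl)-5,5,9-trimethylspiro[5.5]undeca-1,8-dien-3-one | OCC1=CC(=O)CC(C)(C)[C@]12CCC(C)=CC2 | intermediate
13 | (6R)-5,5,9-trimethyl-3-(trimethylsilyloxy)-1-[(trimethylsilyloxy)methyl]spiro[5.5]undeca-1,3,8-triene | C[Si](C)(C)OCC1=CC(O[Si](C)(C)C)=CC(C)(C)[C@]12CCC(C)=CC2 | intermediate
14 | (6S)-4-bromo-5,5,9-trimethyl-1-[(trimethylsilyloxy)methyl]spiro[5.5]undeca-1,8-dien-3-one, both C4 epimers | C[Si](C)(C)OCC1=CC(=O)C(Br)C(C)(C)[C@]12CCC(C)=CC2 | intermediate
15 | (4S,6S)-4-bromo-1-(hydroxymethyl)-5,5,9-trimethylspiro[5.5]undeca-1,8-dien-3-one | OCC1=CC(=O)[C@@H](Br)C(C)(C)[C@]12CCC(C)=CC2 | intermediate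
16 | (3R,4S,6S)-4-bromo-1-(hydroxymethyl)-5,5,9-trimethylspiro[5.5]undeca-1,8-dien-3-ol | OCC1=C[C@@H](O)[C@@H](Br)C(C)(C)[C@]12CCC(C)=CC2 | intermediate
17 | N-allylated 2-nitrobenzenesulfonyl hydrazide of 16 (N attached to the C1 CH2 group) | NN(CC1=C[C@@H](O)[C@@H](Br)C(C)(C)[C@]12CCC(C)=CC2)S(=O)(=O)c1ccccc1[N+](=O)[O-] | intermediate
18 | allylic diazene of 16 (HN=N on the C1 CH2 group) | N=NCC1=C[C@@H](O)[C@@H](Br)C(C)(C)[C@]12CCC(C)=CC2 | intermediate
19 | (3R,4S,6S)-4-bromo-5,5,9-trimethyl-1-methylidenespiro[5.5]undec-8-en-3-ol | C=C1C[C@@H](O)[C@@H](Br)C(C)(C)[C@]12CCC(C)=CC2 | intermediate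
20 | (3R,4S,6S,8S,9S)-4,8-dibromo-9-chloro-5,5,9-trimethyl-1-methylidenespiro[5.5]undecan-3-ol | C=C1C[C@@H](O)[C@@H](Br)C(C)(C)[C@]12CC[C@](C)(Cl)[C@@H](Br)C2 | target

Total step count: 8. Longest linear sequence: 8 steps (1 → 20).

Steps most likely to fail

Step 8. What may go wrong: uptake of Br+ by the exocyclic C1 methylidene, or opening of the bromonium ion by chloride at the secondary carbon C8 (diaxial opening) instead of at C9. The fallback sets out from 19 and comes back at 20, and introduces the halogens in two operations. NBS in aqueous acetone, with water in large excess as the nucleophile, should give the 8-bromo-9-hydroxy compound (bromohydrin) F8. Concentrated aqueous HCl in CH2Cl2 at 0 °C should then ionise only the tertiary alcohol of F8; the neighbouring bromine re-forms the same bromonium ion, so chloride enters at C9 with retention and gives 20.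

Step 5. What may go wrong: competing γ-deprotonation at the hydroxymethyl carbon, acid-induced isomerisation of the γ-hydroxy enone during equilibration, or too small a thermodynamic bias at C4. The fallback sets out from 8 and comes back at 15, and installs bromine before the one-carbon unit. C4 is the only enolisable position of 8, so LDA and Me3SiCl should give the 1-silyloxy-3-alkoxy diene F4, whose terminal carbon C4 is brominated by NBS to the bromo vinylogous ester F5. Addition of the cerium reagent made from 9 gives the carbinol F6, and the acid treatment of step 4 takes it through the MOM ether F7 to 15, the same acid equilibrating C4.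

Step 3. What may go wrong: weak activation of the alkoxy-donated carbonyl of 6 by the acid, acid-induced oligomerisation of isoprene, or poor enantiofacial discrimination in the ion pair. The fallback sets out from 3 and comes back at 8, and sets the quaternary centre by asymmetric allylation in place of cycloaddition. Alkylation of the α′ enolate of 3 (LDA, 4-iodo-2-methylbut-1-ene) gives the alkylated vinylogous ester F1, and LDA with allyl chloroformate gives the allyl enol carbonate F2. Enantioselective decarboxylative allylation (Pd2(dba)3 as the source of zerovalent palladium, tert-butyl-PHOX ligand of the required handedness) gives the α-quaternary ketone F3. Ring-closing metathesis with the second-generation Grubbs catalyst then closes ring B at C8=C9 and returns 8; this detour is held only as a contingency.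

Further compounds
F1 | step 3 | 5,5-dimethyl-6-(3-methylbut-3-en-1-yl)-3-(2-methylpropoxy)cyclohex-2-en-1-one (racemic) | CC(C)COC1=CC(=O)C(CCC(C)=C)C(C)(C)C1
F2 | step 3 | allyl enol carbonate of F1 (3,3-dimethyl-2-(3-methylbut-3-en-1-yl)-5-(2-methylpropoxy)cyclohexa-1,5-dien-1-yl prop-2-en-1-yl carbonate) | C=CCOC(=O)OC1=C(CCC(C)=C)C(C)(C)CC(OCC(C)C)=C1
F3 | step 3 | (6R)-5,5-dimethyl-6-(3-methylbut-3-en-1-yl)-3-(2-methylpropoxy)-6-(prop-2-en-1-yl)cyclohex-2-en-1-one | O=C1C=C(OCC(C)C)CC(C)(C)[C@]1(CC=C)CCC(C)=C
F4 | step 5 | (6R)-5,5,9-trimethyl-3-(2-methylpropoxy)-1-(trimethylsilyloxy)spiro[5.5]undeca-1,3,8-triene | C[Si](C)(C)OC1=CC(OCC(C)C)=CC(C)(C)[C@]12CCC(C)=CC2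
F5 | step 5 | (4S,6R)-4-bromo-5,5,9-trimethyl-3-(2-methylpropoxy)spiro[5.5]undeca-2,8-dien-1-one | O=C1C=C(OCC(C)C)[C@@H](Br)C(C)(C)[C@]12CCC(C)=CC2
F6 | step 5 | (4S,6R)-4-bromo-1-[(methoxymethoxy)methyl]-5,5,9-trimethyl-3-(2-methylpropoxy)spiro[5.5]undeca-2,8-dien-1-ol, both C1 epimers | COCOCC1(O)C=C(OCC(C)C)[C@@H](Br)C(C)(C)[C@]12CCC(C)=CC2
F7 | step 5 | (4S,6S)-4-bromo-1-[(methoxymethoxy)methyl]-5,5,9-trimethylspiro[5.5]undeca-1,8-dien-3-one | COCOCC1=CC(=O)[C@@H](Br)C(C)(C)[C@]12CCC(C)=CC2
F8 | step 8 | (3R,4S,6S,8S,9S)-4,8-dibromo-5,5,9-trimethyl-1-methylidenespiro[5.5]undecane-3,9-diol | C=C1C[C@@H](O)[C@@H](Br)C(C)(C)[C@]12CC[C@](C)(O)[C@@H](Br)C2
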